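Numbering the cyclopentane C1 (quaternary), C2 (CHCH3), C3 (alkylidene carbon), C4 and C5 (CH2), the ring is opened at C3–C4 to a chroman-2-one whose acyl carbon is C3, and this lactone is traced to a prochiral cyclobutanone. The feature used is C1: it carries a methyl group, the aryl carbon ortho to the phenol oxygen and the C2–C3 unit, so CH3–C1–C2–C3 is a four-membered ketone cut open once. In one rhodium-catalysed operation the phenol adds to that ketone, one of two enantiotopic ring bonds is cleaved, and the C1 stereocentre, its methyl group and the lactone ring appear together. The precursor is an achiral 3-(2-hydroxy-4-methylphenyl)cyclobutanone bearing the silyl-protected C5–C4 arm.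

Key step: step 7

Remark on the chemistry: (R)-SEGPHOS is assumed to direct the cleavage toward the (R)-lactone 12; if the sense of induction is the opposite one, (S)-SEGPHOS is used and nothing else changes.
Remark on the chemistry: hydroxy ketones 18 and 19 are written in the open form; a bridged hemiketal tautomer, if present, would react through this open form.

Step 1
Reactants: 1 2-bromo-5-methylphenol
Product: 2 2-(benzyloxy)-1-bromo-4-methylbenzene
Conditions: BnBr, K2CO3, DMF, rt
Reagents that add atoms: benzyl bromide, BrCc1ccccc1
Why: Williamson etherification masks the phenol against acylation in the ketene step, and the benzyl group can later be removed by neutral hydrogenolysis.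

Step 2
Reactants: 3 3-bromobut-3-en-1-ol
Product: 4 [(3-bromobut-3-en-1-yl)oxy](tert-butyl)dimethylsilane
Conditions: TBSCl, imidazole, CH2Cl2, rt
Reagents that add atoms: tert-butyldimethylsilyl chloride, CC(C)(C)[Si](C)(C)Cl
Why: Imidazole-promoted O-silylation gives a primary silyl ether that should tolerate palladium coupling, zinc and hydrogenolysis.

Step 3
Reactants: 2 2-(benzyloxy)-1-bromo-4-methylbenzene; 4 [(3-bromobut-3-en-1-yl)oxy](tert-butyl)dimethylsilane
Product: 6 {[3-(2-(benzyloxy)-4-methylphenyl)but-3-en-1-yl]oxy}(tert-butyl)dimethylsilane, via aryl pinacol boronate 5 (not isolated)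
Conditions: B2pin2, PdCl2(dppf) (cat.), KOAc, 1,4-dioxane, 90 °C; then 4, aq. K3PO4, 90 °C
Reagents that add atoms: none
Why: Miyaura borylation of the aryl bromide followed in the same flask by Suzuki–Miyaura coupling with the 2-bromoalkene joins the aryl carbon to the future C1 and gives the 1,1-disubstituted styrene.

Step 4
Reactants: 6 {[3-(2-(benzyloxy)-4-methylphenyl)but-3-en-1-yl]oxy}(tert-butyl)dimethylsilane; 7 trichloroacetyl chloride
Product: 9 racemic 3-[2-(benzyloxy)-4-methylphenyl]-3-{2-[(tert-butyldimethylsilyl)oxy]ethyl}-2,2-dichlorocyclobutan-1-one, via dichloroketene 8 (not isolated)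
Conditions: Zn–Cu couple, POCl3, Et2O, rt
Reagents that add atoms: none
Why: The thermal [2+2] cycloaddition of dichloroketene (zinc dehalogenation of the acid chloride) to an electron-rich 1,1-disubstituted alkene is regioselective, the ketene carbonyl carbon bonding to the terminal CH2, so that the aryl-bearing carbon becomes position 3 of the cyclobutanone.

Step 5
Reactants: 9 racemic 3-[2-(benzyloxy)-4-methylphenyl]-3-{2-[(tert-butyldimethylsilyl)oxy]ethyl}-2,2-dichlorocyclobutan-1-one
Product: 10 3-[2-(benzyloxy)-4-methylphenyl]-3-{2-[(tert-butyldimethylsilyl)oxy]ethyl}cyclobutan-1-one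
Conditions: Zn, NH4Cl, MeOH, rt
Reagents that add atoms: none
Why: Zinc reductive dechlorination of the alpha,alpha-dichloroketone in a buffered medium removes both chlorines and with them the only stereocentre, leaving a cyclobutanone with a mirror plane and an intact silyl ether.

Step 6
Reactants: 10 3-[2-(benzyloxy)-4-methylphenyl]-3-{2-[(tert-butyldimethylsilyl)oxy]ethyl}cyclobutan-1-one
Product: 11 3-{2-[(tert-butyldimethylsilyl)oxy]ethyl}-3-(2-hydroxy-4-methylphenyl)cyclobutan-1-one
Conditions: H2 (1 atm), Pd/C, EtOAc, rt
Reagents that add atoms: none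
Why: Catalytic hydrogenolysis of the benzyl ether frees the phenol under neutral conditions that should leave the strained ketone and the silyl ether untouched.

Step 7
Reactants: 11 3-{2-[(tert-butyldimethylsilyl)oxy]ethyl}-3-(2-hydroxy-4-methylphenyl)cyclobutan-1-one
Product: 12 (4R)-4-{2-[(tert-butyldimethylsilyl)oxy]ethyl}-4,7-dimethylchroman-2-one
Conditions: [Rh(OH)(cod)]2 (cat.), (R)-SEGPHOS (cat.), toluene, rt
Reagents that add atoms: none
Why: The hydroxo ligand on monovalent rhodium is exchanged for the substrate phenoxide, the rhodium aryloxide adds across the strained ketone to give a rhodium cyclobutanolate that already holds the new O–C3 bond, and beta-carbon elimination then breaks one of the two acyl–CH2 ring bonds with release of ring strain. The primary alkylrhodium so formed has no beta-hydrogen, its only neighbour being quaternary C1, so it is protonated by the next phenol molecule to the C1 methyl group and the aryloxide is regenerated. The closest known reaction type is the rhodium-catalysed asymmetric ring opening of 3-(2-hydroxyaryl)cyclobutanones to 4,4-disubstituted 3,4-dihydrocoumarins. The one ring formed, the six-membered lactone, closes by 6-exo-trig attack of the aryloxide oxygen on the carbonyl carbon. The C1 stereocentre is fixed at the bond-breaking event, where the chiral bisphosphine decides which enantiotopic bond migrates to rhodium. The only selectivity needed is this one, and the substrate secures it by being achiral with a single ketone, by anchoring the metal through its phenoxide, and by offering no beta-hydrogen or second reactive site.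

Step 8
Reactants: 12 (4R)-4-{2-[(tert-butyldimethylsilyl)oxy]ethyl}-4,7-dimethylchroman-2-one
Product: 14 (3R,4R)-4-{2-[(tert-butyldimethylsilyl)oxy]ethyl}-3,4,7-trimethylchroman-2-one, via lithium enolate 13 (not isolated)
Conditions: LDA (1.05 equiv), THF, −78 °C; MeI, −78 °C
Reagents that add atoms: iodomethane, CI
Why: Enolate alkylation (SN2 on iodomethane) should take place on the face opposite the larger silyloxyethyl group of the neighbouring quaternary carbon, which puts the new methyl group cis to the C1 methyl group in the lactone and therefore cis to the aryl group once C3–C4 is closed.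

Step 9
Reactants: 14 (3R,4R)-4-{2-[(tert-butyldimethylsilyl)oxy]ethyl}-3,4,7-trimethylchroman-2-one
Product: 15 (3R,4R)-4-(2-bromoethyl)-3,4,7-trimethylchroman-2-one
Conditions: Ph3PBr2, CH2Cl2, 0 °C to rt
Reagents that add atoms: triphenylphosphine dibromide, BrP(Br)(c1ccccc1)(c1ccccc1)c1ccccc1
Why: Direct bromodesilylation (oxyphosphonium formation, loss of the silyl bromide, SN2 by bromide) exchanges the silyl ether for bromide without ever freeing the primary alcohol, which would be expected to transesterify the aryl lactone into a six-membered alkyl lactone.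

Step 10
Reactants: 15 (3R,4R)-4-(2-bromoethyl)-3,4,7-trimethylchroman-2-one
Product: 16 (3R,4R)-4-(2-iodoethyl)-3,4,7-trimethylchroman-2-one
Conditions: NaI, acetone, reflux
Reagents that add atoms: sodium iodide, [Na+].[I-]
Why: Finkelstein halide exchange, driven by precipitation of sodium bromide, provides the primary iodide that undergoes clean halogen–lithium exchange.

Step 11
Reactants: 16 (3R,4R)-4-(2-iodoethyl)-3,4,7-trimethylchroman-2-one
Product: 18 (2R,3R)-3-(2-hydroxy-4-methylphenyl)-2,3-dimethylcyclopentan-1-one, via primary alkyllithium 17 (not isolated)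
Conditions: t-BuLi (2.1 equiv), Et2O–pentane, −78 °C; then aq. NH4Cl, −78 °C
Reagents that add atoms: none
Why: Iodine–lithium exchange should outrun attack of tert-butyllithium on the carbonyl, and the alkyllithium then closes C3–C4 by 5-exo-trig intramolecular acylation (Parham-type cyclisation) with the aryloxide as leaving group, which frees the phenol and leaves C1 and C2 untouched at low temperature.

Step 12
Reactants: 18 (2R,3R)-3-(2-hydroxy-4-methylphenyl)-2,3-dimethylcyclopentan-1-one
Product: 19 (2R,3R)-3-(5-bromo-2-hydroxy-4-methylphenyl)-2,3-dimethylcyclopentan-1-one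
Conditions: NBS (1.0 equiv), MeCN, 0 °C, dark
Reagents that add atoms: N-bromosuccinimide, O=C1CCC(=O)N1Br
Why: Electrophilic aromatic bromination of the phenol should go para to the hydroxyl group, the only unhindered activated position, and is placed before the olefination so that no alkene competes for the bromine.

Step 13
Reactants: 19 (2R,3R)-3-(5-bromo-2-hydroxy-4-methylphenyl)-2,3-dimethylcyclopentan-1-one
Product: 20 4-bromo-2-[(1R,2R,3E)-3-(bromomethylidene)-1,2-dimethylcyclopentyl]-5-methylphenol
Conditions: Ph3P(CH2Br)Br (3 equiv), KOtBu, THF, −78 °C to rt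
Reagents that add atoms: (bromomethyl)triphenylphosphonium bromide, [Br-].BrC[P+](c1ccccc1)(c1ccccc1)c1ccccc1
Why: Wittig olefination with the bromomethylidene ylide (one equivalent is spent on the phenol) should place bromine on the side of the unbranched C4 methylene and away from the branched C2, giving the E alkene, while the low temperature and the modest basicity of the halo-ylide protect the epimerisable C2 centre.

Compound list
1 | 2-bromo-5-methylphenol | Cc1ccc(Br)c(O)c1 | starting material
2 | 2-(benzyloxy)-1-bromo-4-methylbenzene | Cc1ccc(Br)c(OCc2ccccc2)c1 | intermediate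
3 | 3-bromobut-3-en-1-ol | OCCC(Br)=C | starting material
4 | [(3-bromobut-3-en-1-yl)oxy](tert-butyl)dimethylsilane | C=C(Br)CCO[Si](C)(C)C(C)(C)C | intermediate
5 | 2-[2-(benzyloxy)-4-methylphenyl]-4,4,5,5-tetramethyl-1,3,2-dioxaborolane | Cc1ccc(B2OC(C)(C)C(C)(C)O2)c(OCc3ccccc3)c1 | intermediate (not isolated)
6 | {[3-(2-(benzyloxy)-4-methylphenyl)but-3-en-1-yl]oxy}(tert-butyl)dimethylsilane | Cc1ccc(C(=C)CCO[Si](C)(C)C(C)(C)C)c(OCc2ccccc2)c1 | intermediate
7 | trichloroacetyl chloride | O=C(Cl)C(Cl)(Cl)Cl | starting material
8 | dichloroketene | ClC(Cl)=C=O | intermediate (not isolated)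
9 | racemic 3-[2-(benzyloxy)-4-methylphenyl]-3-{2-[(tert-butyldimethylsilyl)oxy]ethyl}-2,2-dichlorocyclobutan-1-one | Cc1ccc(C2(CCO[Si](C)(C)C(C)(C)C)CC(=O)C2(Cl)Cl)c(OCc3ccccc3)c1 | intermediate
10 | 3-[2-(benzyloxy)-4-methylphenyl]-3-{2-[(tert-butyldimethylsilyl)oxy]ethyl}cyclobutan-1-one (achiral) | Cc1ccc(C2(CCO[Si](C)(C)C(C)(C)C)CC(=O)C2)c(OCc3ccccc3)c1 | intermediate
11 | 3-{2-[(tert-butyldimethylsilyl)oxy]ethyl}-3-(2-hydroxy-4-methylphenyl)cyclobutan-1-one (achiral) | Cc1ccc(C2(CCO[Si](C)(C)C(C)(C)C)CC(=O)C2)c(O)c1 | intermediate
12 | (4R)-4-{2-[(tert-butyldimethylsilyl)oxy]ethyl}-4,7-dimethylchroman-2-one | Cc1ccc2c(c1)OC(=O)C[C@@]2(C)CCO[Si](C)(C)C(C)(C)C | intermediate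
13 | lithium enolate of 12 | Cc1ccc2c(c1)OC(O[Li])=C[C@@]2(C)CCO[Si](C)(C)C(C)(C)C | intermediate (not isolated)
14 | (3R,4R)-4-{2-[(tert-butyldimethylsilyl)oxy]ethyl}-3,4,7-trimethylchroman-2-one | Cc1ccc2c(c1)OC(=O)[C@H](C)[C@@]2(C)CCO[Si](C)(C)C(C)(C)C | intermediate
15 | (3R,4R)-4-(2-bromoethyl)-3,4,7-trimethylchroman-2-one | Cc1ccc2c(c1)OC(=O)[C@H](C)[C@@]2(C)CCBr | intermediate
16 | (3R,4R)-4-(2-iodoethyl)-3,4,7-trimethylchroman-2-one | Cc1ccc2c(c1)OC(=O)[C@H](C)[C@@]2(C)CCI | intermediate
17 | (3R,4R)-4-(2-lithioethyl)-3,4,7-trimethylchroman-2-one | Cc1ccc2c(c1)OC(=O)[C@H](C)[C@@]2(C)CC[Li] | intermediate (not isolated)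
18 | (2R,3R)-3-(2-hydroxy-4-methylphenyl)-2,3-dimethylcyclopentan-1-one | Cc1ccc([C@]2(C)CCC(=O)[C@@H]2C)c(O)c1 | intermediate
19 | (2R,3R)-3-(5-bromo-2-hydroxy-4-methylphenyl)-2,3-dimethylcyclopentan-1-one | Cc1cc(O)c([C@]2(C)CCC(=O)[C@@H]2C)cc1Br | intermediate
20 | 4-bromo-2-[(1R,2R,3E)-3-(bromomethylidene)-1,2-dimethylcyclopentyl]-5-methylphenol | Cc1cc(O)c([C@]2(C)CC/C(=C\Br)[C@@H]2C)cc1Br | target

Total step count: 13. Longest linear sequence: 12 steps (from 1 through steps 1 and 3 to 13; step 2 is a one-step side branch).

Steps most likely to fail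

Step 13. The basic ylide may enolise the ketone and so erode the C2 configuration, and the geometry of the new alkene may be incompletely controlled during oxaphosphetane formation. The fallback sets out from 19. A boron–Wittig olefination with lithiated bis(pinacolboryl)methane (CH2(Bpin)2, LiTMP, THF, −78 °C, one further equivalent of base for the phenol) should give, under less basic conditions and with boron remote from C2, the (E)-alkenyl pinacol boronate of the target skeleton F1. Stereoretentive bromodeboronation with CuBr2 in aqueous methanol then returns to the route at 20.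

Step 8. Facial selectivity in the enolate alkylation may be poor, because the two groups on the neighbouring quaternary carbon differ only moderately in size; the wrong face would lead to the C2 epimer of the target. The fallback sets out from 12. The lithium enolate is aminomethylated with dimethylmethylideneammonium iodide to the Mannich base F2. This is quaternised with iodomethane to the trimethylammonium iodide F3 and eliminated with DBU to the 3-methylidene lactone F4. Hydrogenation of this exocyclic alkene under catalyst control then sets C2 independently of the weak substrate bias and returns to the route at 14. The catalyst is Ru(OAc)2[(S)-BINAP] or its mirror image, whichever is found to deliver hydrogen to the face that carries the C5 chain.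

Step 11. tert-Butyllithium may add directly to the reactive aryl ester, or the alkyllithium may abstract the proton alpha to the carbonyl, instead of closing the ring. The fallback sets out from 16. SmI2 with catalytic tris(dibenzoylmethanato)iron, Fe(dbm)3, in THF at −30 to 0 °C generates a far less basic organosamarium species that performs the same intramolecular acyl substitution under Barbier conditions. It returns to the route at 18 and makes no compound outside the list (entry F0).

Further compounds
F1 | step 13 | 4-bromo-2-{1,2-dimethyl-3-[(E)-(4,4,5,5-tetramethyl-1,3,2-dioxaborolan-2-yl)methylidene]cyclopentyl}-5-methylphenol, ring stereocentres as in 19 | Cc1cc(O)c([C@]2(C)CC/C(=C\B3OC(C)(C)C(C)(C)O3)[C@@H]2C)cc1Br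
F2 | step 8 | 4-{2-[(tert-butyldimethylsilyl)oxy]ethyl}-3-[(dimethylamino)methyl]-4,7-dimethylchroman-2-one, C4 as in 12, both C3 epimers | Cc1ccc2c(c1)OC(=O)C(CN(C)C)[C@@]2(C)CCO[Si](C)(C)C(C)(C)C
F3 | step 8 | trimethylammonium iodide of F2 | Cc1ccc2c(c1)OC(=O)C(C[N+](C)(C)C)[C@@]2(C)CCO[Si](C)(C)C(C)(C)C.[I-]
F4 | step 8 | 4-{2-[(tert-butyldimethylsilyl)oxy]ethyl}-4,7-dimethyl-3-methylidenechroman-2-one, C4 arranged as in 12 | Cc1ccc2c(c1)OC(=O)C(=C)[C@@]2(C)CCO[Si](C)(C)C(C)(C)C
F0 | step 11 | none | none
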